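Locants follow the open-chain precursor: C1 (CHI, later ring CH2), C2, C3 (ring C=O), C4 (ring CH bearing the cyclopropyl group), C5 (quaternary ring carbon), C6 (benzylic CH).
Retrosynthetic cuts, in order: the three phenol O–H (as O–CH3) and the two aryl–CHO bonds; the ring bond C1–C5 together with one C–H of the methyl group on C5; C3–C4; C4–C5; the bond from C6 to the isobutyl CH2.
Enabling feature: in the cyclopentanone, quaternary C5 carries a CH3 and is flanked by the ring CH2 C1. This is what results when an alkenylpalladium adds to the substituted end of a C5=CH2 alkene and the β-hydrogen-free CH2–Pd is then reduced to CH3.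
Forward order: the cyclopropane arrives intact in fragment 1 (aldehyde carbon = C4) from (+)-2-carene. Fragment 2 (arene, C6, C5 and its methylidene) is joined at C4–C5, a three-carbon ynal at C3–C4, and the cyclopentenone, the only ring that is built, closes at C1–C5.
Stereochemistry: both cyclopropane centres come from 2-carene, C6 from an oxazolidinone-directed alkylation, C5 from C6 in the ring closure, and C4 from equilibration to the trans-disposed ketone.

Key step: step 17

Remark: Ar = 2,4,6-trimethoxyphenyl; cPr* = the cis-2,2-dimethyl-3-[2-(2-methyl-1,3-dioxolan-2-yl)ethyl]cyclopropyl group in the carene-derived configuration. Between the fragment coupling and the key step, C4 is in turn a carbinol carbon, an alkene carbon and a labile α-carbon. Those compounds are therefore carried as epimer mixtures, and their SMILES leave C4 and any carbinol carbon open. 2-(2,4,6-Trimethoxyphenyl)acetic acid is assumed to be a catalogue compound.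

Step 1
Reactants: 1 (+)-2-carene [(1S,6R)-3,7,7-trimethylbicyclo[4.1.0]hept-2-ene]
Product: 3 (1S,3R)-2,2-dimethyl-3-(3-oxobutyl)cyclopropane-1-carbaldehyde (cis), via secondary ozonide 2 (not isolated)
Conditions: O3, CH2Cl2, −78 °C; then PPh3, −78 °C → rt
Reagents that add atoms: ozone, [O-][O+]=O
Why: Ozonolysis cleaves the only alkene into a methyl ketone and an aldehyde, and the two cyclopropane stereocentres are not touched.

Step 2
Reactants: 3 keto aldehyde
Product: 4 4-[(1R,3S)-3-(hydroxymethyl)-2,2-dimethylcyclopropyl]butan-2-one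
Conditions: NaBH(OAc)3, CH2Cl2, rt
Reagents that add atoms: none
Why: The mild acyloxyborohydride reduces aldehydes but not unactivated ketones, so this chemoselective reduction frees the ketone for separate protection.

Step 3
Reactants: 4 keto alcohol
Product: 5 {(1S,3R)-2,2-dimethyl-3-[2-(2-methyl-1,3-dioxolan-2-yl)ethyl]cyclopropyl}methanol
Conditions: HOCH2CH2OH, PPTS (cat.), benzene, reflux, Dean–Stark
Reagents that add atoms: ethylene glycol, OCCO
Why: Acid-catalysed ketalisation with azeotropic removal of water protects the methyl ketone, and PPTS is too weak an acid to ionise the primary cyclopropylcarbinol.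

Step 4
Reactants: 5 ketal alcohol
Product: 6 (1S,3R)-2,2-dimethyl-3-[2-(2-methyl-1,3-dioxolan-2-yl)ethyl]cyclopropane-1-carbaldehyde (cPr*–CHO)
Conditions: n-Pr4NRuO4 (5 mol %), NMO, 4 Å MS, CH2Cl2, rt
Reagents that add atoms: none
Why: The Ley–Griffith oxidation stops at the aldehyde under neutral conditions, so the ketal survives and the cis aldehyde does not epimerise.

Step 5
Reactants: 7 2-(2,4,6-trimethoxyphenyl)acetic acid; 8 (R)-4-benzyl-1,3-oxazolidin-2-one
Product: 10 (R)-4-benzyl-3-[2-(2,4,6-trimethoxyphenyl)acetyl]oxazolidin-2-one, via mixed pivalic anhydride 9 (not isolated)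
Conditions: t-BuCOCl, Et3N, THF, −20 °C; then 8, LiCl, −20 °C → rt
Reagents that add atoms: none
Why: N-Acylation of the oxazolidinone through the mixed anhydride is the standard loading of an Evans auxiliary, and attack occurs at the less hindered arylacetyl carbonyl.

Step 6
Reactants: 10 arylacetyl imide; 11 3-bromo-2-methylprop-1-ene (methallyl bromide)
Product: 13 (R)-4-benzyl-3-[(R)-4-methyl-2-(2,4,6-trimethoxyphenyl)pent-4-enoyl]oxazolidin-2-one, via sodium Z-enolate 12 (not isolated)
Conditions: NaN(SiMe3)2, THF, −78 °C; then 11, −78 → −40 °C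
Reagents that add atoms: none
Why: In this Evans asymmetric alkylation the chelated Z-enolate takes the reactive allylic bromide on the face away from the benzyl group, which sets C6 as R (the descriptor becomes S later through a change of substituent priorities only).

Step 7
Reactants: 13 methallylated imide
Product: 14 (R)-4-benzyl-3-[(R)-4-methyl-2-(2,4,6-trimethoxyphenyl)pentanoyl]oxazolidin-2-one
Conditions: H2 (1 atm), Pd/C (10 wt %), EtOAc, rt
Reagents that add atoms: none
Why: Heterogeneous hydrogenation saturates the unhindered 1,1-disubstituted alkene to the isobutyl group and so removes an alkene that would otherwise intercept the alkylpalladium of the key step.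

Step 8
Reactants: 14 saturated imide
Product: 15 S-ethyl (R)-4-methyl-2-(2,4,6-trimethoxyphenyl)pentanethioate
Conditions: EtSH (2 equiv), n-BuLi (1.5 equiv), THF, 0 °C
Reagents that add atoms: ethanethiol, CCS
Why: Lithium thiolate attacks the exocyclic carbonyl of hindered N-acyloxazolidinones selectively (transthioesterification), and the excess thiol keeps the medium too weakly basic to racemise C6.

Step 9
Reactants: 15 thioester
Product: 16 (R)-5-methyl-3-(2,4,6-trimethoxyphenyl)hexan-2-one
Conditions: Me2CuLi (from MeLi and CuI), Et2O, −78 → −40 °C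
Reagents that add atoms: methyllithium (delivered as Me2CuLi), [Li]C
Why: Gilman cuprates turn thioesters into ketones without over-addition and are too weakly basic to enolise the α-aryl ketone.

Step 10
Reactants: 16 methyl ketone
Product: 18 (R)-5-methyl-3-(2,4,6-trimethoxyphenyl)hex-1-en-2-yl trifluoromethanesulfonate, via terminal lithium enolate 17 (not isolated)
Conditions: LiN(i-Pr)2, THF, −78 °C (ketone added to base); then PhNTf2, −78 → 0 °C
Reagents that add atoms: N-phenylbis(trifluoromethanesulfonimide), O=S(=O)(N(c1ccccc1)S(=O)(=O)C(F)(F)F)C(F)(F)F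
Why: Kinetic deprotonation takes a methyl proton because C6–H is shielded by the di-ortho-substituted arene and the isobutyl group, and O-sulfonylation of the enolate gives the 2-triflyloxy-1-alkene with C6 intact.

Step 11
Reactants: 6 cPr*–CHO; 18 alkenyl triflate
Product: 19 (3S)-1-cPr*-5-methyl-2-methylidene-3-(2,4,6-trimethoxyphenyl)hexan-1-ol (carbinol epimers)
Conditions: CrCl2 (5 equiv), NiCl2 (2 mol %), DMF, rt
Reagents that add atoms: none
Why: In the Nozaki–Hiyama–Kishi coupling nickel activates the triflate and the derived alkenylchromium adds only to the aldehyde, tolerating ketal and steric crowding; the new carbinol centre is not controlled and is erased in step 13.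

Step 12
Reactants: 19 allylic alcohol
Product: 20 methyl carbonate of 19
Conditions: ClCO2Me, pyridine, DMAP (cat.), CH2Cl2, 0 °C → rt
Reagents that add atoms: methyl chloroformate, COC(=O)Cl
Why: DMAP-catalysed acylation installs the leaving group for the next step and avoids acid, which would ionise this allylic cyclopropylcarbinyl position.

Step 13
Reactants: 20 allylic carbonate
Product: 21 pinacol (E)-allylboronate cPr*–CH=C[CH(i-Bu)Ar]–CH2–B(pin) with C6 S
Conditions: B2pin2, CuCl (10 mol %), Xantphos (10 mol %), KOt-Bu (20 mol %), THF, rt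
Reagents that add atoms: bis(pinacolato)diboron, CC1(C)OB(OC1(C)C)B1OC(C)(C)C(C)(C)O1
Why: In this copper-catalysed γ-selective (SN2′) borylation of an allylic carbonate, the borylcopper species delivers boron to the open CH2 terminus as carbonate leaves; the alkene should form with cPr* trans to the large C6 group, and its geometry has no consequence.

Step 14
Reactants: 21 allylboronate; 22 3-(trimethylsilyl)prop-2-ynal
Product: 24 (6S)-4-cPr*-8-methyl-5-methylidene-6-(2,4,6-trimethoxyphenyl)non-1-yn-3-ol (mixture at C3 and C4), via O-boryl silylalkynol 23 (not isolated)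
Conditions: toluene, rt → 50 °C; then K2CO3, MeOH, rt
Reagents that add atoms: none
Why: Allylboration through a six-membered chair joins the γ-carbon C4 to the slim, electrophilic ynal and regenerates the C5=CH2 alkene, and methanolic carbonate then cleaves O–B and C–Si; C3 and C4 form without useful facial control, C3 being erased in step 15 and C4 settled in steps 17 and 18.

Step 15
Reactants: 24 propargylic alcohol
Product: 25 (6S)-4-cPr*-8-methyl-5-methylidene-6-(2,4,6-trimethoxyphenyl)non-1-yn-3-one
Conditions: Dess–Martin periodinane, CH2Cl2, 0 °C → rt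
Reagents that add atoms: none
Why: Dess–Martin oxidation of the secondary propargylic alcohol is fast and non-basic, so the ynone should form without the C5 alkene moving into conjugation.

Step 16
Reactants: 25 terminal ynone
Product: 26 (1Z,6S)-4-cPr*-1-iodo-8-methyl-5-methylidene-6-(2,4,6-trimethoxyphenyl)non-1-en-3-one
Conditions: NaI, AcOH (5 equiv), MeCN, 0 °C → rt, dark
Reagents that add atoms: sodium iodide, [Na+].[I-]
Why: Hydroiodination of the ynone proceeds by conjugate addition of iodide and protonation of the allenolate anti to iodine, which gives the Z-β-iodoenone under acid too weak to harm the ketal or the alkene.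

Step 17
Reactants: 26 (Z)-β-iodoenone
Product: 27 (4R,5R)-5-cPr*-4-methyl-4-[(1S)-3-methyl-1-(2,4,6-trimethoxyphenyl)butyl]cyclopent-2-en-1-one
Conditions: Pd(OAc)2 (10 mol %), PPh3 (30 mol %), HCO2Na (5 equiv), DMF, 60 °C, degassed
Reagents that add atoms: none
Why: Proposed new method: zerovalent palladium, formed from Pd(OAc)2 and PPh3, inserts into the C1–I bond of 26, the (Z)-alkenylpalladium adds syn across the C5=CH2 alkene so that C1 bonds to C5, and the resulting CH2–Pd species, which sits on a quaternary carbon and has no β-hydrogen, exchanges iodide for formate, loses CO2 and reductively eliminates to leave the C5 methyl group. The closest known reaction type is the formate-terminated (reductive) Heck cyclisation of aryl and unactivated alkenyl iodides onto 1,1-disubstituted alkenes; what is new is an acyclic (Z)-β-iodoenone with an enolisable α′-carbon as the halide partner. The one ring formed, the cyclopentenone, closes in the 5-exo-trig mode, because the three-atom tether C2–C3–C4 lets the C1–Pd bond align with the near alkene carbon C5 but not with the far CH2. The new quaternary centre C5 is controlled by C6: in the insertion transition state the small C6–H points towards the palladium-bearing CH2, the trimethoxyphenyl group stands anti to the incoming C1 and the isobutyl group lies to the outside, so C1 should bond to the alkene face away from the arene. C4 should epimerise through its dienol faster than the ring closes, so both epimers drain through the transition state that places cPr* trans to the bulky C6 substituent, which is also the more stable arrangement in 27. The step needs insertion to outrun hydride capture at C1, migration of the alkene into conjugation and 3-exo attack of CH2–Pd on the new enone; the Z geometry and short tether speed insertion, amine-free and chloride-free HCO2Na keeps the medium near neutral, the conjugated isomer would be a strained tetrasubstituted alkene, and the large excess of formate traps the alkylpalladium.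

Step 18
Reactants: 27 cyclopentenone
Product: 28 (2R,3R)-2-cPr*-3-methyl-3-[(1S)-3-methyl-1-(2,4,6-trimethoxyphenyl)butyl]cyclopentan-1-one
Conditions: H2 (1 atm), Pd/C (10 wt %), EtOAc, rt; filter; then DBU (0.2 equiv), toluene, rt
Reagents that add atoms: none
Why: Catalytic hydrogenation saturates the disubstituted enone alkene while the unconjugated cyclopropane and the arene stay intact, and DBU then equilibrates any C4 epimer to the more stable ketone with cPr* trans to the large C6 group, the ketal blocking an intramolecular aldol reaction.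

Step 19
Reactants: 28 ketal ketone
Product: 29 (2R,3R)-2-[(1R,3R)-2,2-dimethyl-3-(3-oxobutyl)cyclopropyl]-3-methyl-3-[(1S)-3-methyl-1-(2,4,6-trimethoxyphenyl)butyl]cyclopentan-1-one
Conditions: 1 M HCl, THF, rt
Reagents that add atoms: water, O
Why: Aqueous acid hydrolyses the dioxolane to the methyl ketone, C4 is already in its stable configuration, and nothing else in 28 is acid-labile at room temperature.

Step 20
Reactants: 29 diketone
Product: 31 tri-O-methylmacrocarpal N (3,5-diformyl derivative of 29), via bis(chloromethoxymethyl)arene 30 (not isolated)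
Conditions: Cl2CHOMe (6 equiv), TiCl4 (6 equiv), CH2Cl2, −78 → 0 °C; then ice-cold 1 M HCl
Reagents that add atoms: dichloromethyl methyl ether, COC(Cl)Cl; water, O
Why: In the twofold Rieche formylation the TiCl4-activated ether attacks the two free ring positions, each flanked by two methoxy groups and the only nucleophilic carbons present, and the α-chloro ethers are hydrolysed to the aldehydes.

Step 21
Reactants: 31 tri-O-methylmacrocarpal N
Product: 32 macrocarpal N
Conditions: BCl3 (10 equiv), CH2Cl2, −78 °C → rt
Reagents that add atoms: none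
Why: BCl3 cleaves aryl methyl ethers that lie ortho to a carbonyl group through a six-membered boron chelate, and each of the three methoxy groups has a formyl neighbour, while ketones and the unactivated cyclopropane should be left alone.

Compound list
1 | (+)-2-carene, (1S,6R)-3,7,7-trimethylbicyclo[4.1.0]hept-2-ene | CC1=C[C@H]2[C@@H](CC1)C2(C)C | starting material
2 | secondary ozonide of 1 (1,2,4-trioxolane across the former alkene) | CC12CC[C@@H]3[C@H](C(OO1)O2)C3(C)C | intermediate
3 | (1S,3R)-2,2-dimethyl-3-(3-oxobutyl)cyclopropane-1-carbaldehyde | CC(=O)CC[C@@H]1[C@H](C=O)C1(C)C | intermediate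
4 | 4-[(1R,3S)-3-(hydroxymethyl)-2,2-dimethylcyclopropyl]butan-2-one | CC(=O)CC[C@@H]1[C@H](CO)C1(C)C | intermediate
5 | {(1S,3R)-2,2-dimethyl-3-[2-(2-methyl-1,3-dioxolan-2-yl)ethyl]cyclopropyl}methanol | CC2(OCCO2)CC[C@@H]1[C@H](CO)C1(C)C | intermediate
6 | (1S,3R)-2,2-dimethyl-3-[2-(2-methyl-1,3-dioxolan-2-yl)ethyl]cyclopropane-1-carbaldehyde | CC2(OCCO2)CC[C@@H]1[C@H](C=O)C1(C)C | intermediate
7 | 2-(2,4,6-trimethoxyphenyl)acetic acid | COc1cc(OC)c(CC(=O)O)c(OC)c1 | starting material
8 | (R)-4-benzyl-1,3-oxazolidin-2-one | O=C1N[C@H](Cc2ccccc2)CO1 | starting material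
9 | 2-(2,4,6-trimethoxyphenyl)acetic pivalic anhydride | COc1cc(OC)c(CC(=O)OC(=O)C(C)(C)C)c(OC)c1 | intermediate
10 | (R)-4-benzyl-3-[2-(2,4,6-trimethoxyphenyl)acetyl]oxazolidin-2-one | COc1cc(OC)c(CC(=O)N2[C@H](Cc3ccccc3)COC2=O)c(OC)c1 | intermediate
11 | 3-bromo-2-methylprop-1-ene | C=C(C)CBr | starting material
12 | sodium Z-enolate of 10 | [Na+].[O-]/C(=C\c1c(OC)cc(OC)cc1OC)N1[C@H](Cc2ccccc2)COC1=O | intermediate
13 | (R)-4-benzyl-3-[(R)-4-methyl-2-(2,4,6-trimethoxyphenyl)pent-4-enoyl]oxazolidin-2-one | O=C([C@H](CC(C)=C)c1c(OC)cc(OC)cc1OC)N1[C@H](Cc2ccccc2)COC1=O | intermediate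
14 | (R)-4-benzyl-3-[(R)-4-methyl-2-(2,4,6-trimethoxyphenyl)pentanoyl]oxazolidin-2-one | O=C([C@H](CC(C)C)c1c(OC)cc(OC)cc1OC)N1[C@H](Cc2ccccc2)COC1=O | intermediate
15 | S-ethyl (R)-4-methyl-2-(2,4,6-trimethoxyphenyl)pentanethioate | CCSC(=O)[C@H](CC(C)C)c1c(OC)cc(OC)cc1OC | intermediate
16 | (R)-5-methyl-3-(2,4,6-trimethoxyphenyl)hexan-2-one | CC(=O)[C@H](CC(C)C)c1c(OC)cc(OC)cc1OC | intermediate
17 | terminal lithium enolate of 16 | [Li+].[O-]C(=C)[C@H](CC(C)C)c1c(OC)cc(OC)cc1OC | intermediate
18 | (R)-5-methyl-3-(2,4,6-trimethoxyphenyl)hex-1-en-2-yl trifluoromethanesulfonate | C=C(OS(=O)(=O)C(F)(F)F)[C@H](CC(C)C)c1c(OC)cc(OC)cc1OC | intermediate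
19 | (3S)-1-cPr*-5-methyl-2-methylidene-3-(2,4,6-trimethoxyphenyl)hexan-1-ol, carbinol epimers | CC3(OCCO3)CC[C@@H]1[C@H](C(O)C(=C)[C@H](CC(C)C)c2c(OC)cc(OC)cc2OC)C1(C)C | intermediate
20 | methyl carbonate of 19 | CC3(OCCO3)CC[C@@H]1[C@H](C(OC(=O)OC)C(=C)[C@H](CC(C)C)c2c(OC)cc(OC)cc2OC)C1(C)C | intermediate
21 | pinacol (E)-allylboronate cPr*–CH=C[CH(i-Bu)Ar]–CH2–B(pin), C6 S | CC3(OCCO3)CC[C@@H]1[C@H](/C=C(\CB2OC(C)(C)C(C)(C)O2)[C@H](CC(C)C)c2c(OC)cc(OC)cc2OC)C1(C)C | intermediate
22 | 3-(trimethylsilyl)prop-2-ynal | C[Si](C)(C)C#CC=O | starting material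
23 | O-(pinacolatoboryl) ether of the 1-trimethylsilyl derivative of 24 | CC3(OCCO3)CC[C@@H]1[C@H](C(C(OB2OC(C)(C)C(C)(C)O2)C#C[Si](C)(C)C)C(=C)[C@H](CC(C)C)c2c(OC)cc(OC)cc2OC)C1(C)C | intermediate
24 | (6S)-4-cPr*-8-methyl-5-methylidene-6-(2,4,6-trimethoxyphenyl)non-1-yn-3-ol, mixture at C3 and C4 | CC3(OCCO3)CC[C@@H]1[C@H](C(C(O)C#C)C(=C)[C@H](CC(C)C)c2c(OC)cc(OC)cc2OC)C1(C)C | intermediate
25 | (6S)-4-cPr*-8-methyl-5-methylidene-6-(2,4,6-trimethoxyphenyl)non-1-yn-3-one, C4 epimers | CC3(OCCO3)CC[C@@H]1[C@H](C(C(=O)C#C)C(=C)[C@H](CC(C)C)c2c(OC)cc(OC)cc2OC)C1(C)C | intermediate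
26 | (1Z,6S)-4-cPr*-1-iodo-8-methyl-5-methylidene-6-(2,4,6-trimethoxyphenyl)non-1-en-3-one, interconverting C4 epimers | CC3(OCCO3)CC[C@@H]1[C@H](C(C(=O)/C=C\I)C(=C)[C@H](CC(C)C)c2c(OC)cc(OC)cc2OC)C1(C)C | intermediate
27 | (4R,5R)-5-cPr*-4-methyl-4-[(1S)-3-methyl-1-(2,4,6-trimethoxyphenyl)butyl]cyclopent-2-en-1-one | CC3(OCCO3)CC[C@@H]1[C@H]([C@H]2C(=O)C=C[C@]2(C)[C@H](CC(C)C)c2c(OC)cc(OC)cc2OC)C1(C)C | intermediate
28 | (2R,3R)-2-cPr*-3-methyl-3-[(1S)-3-methyl-1-(2,4,6-trimethoxyphenyl)butyl]cyclopentan-1-one | CC3(OCCO3)CC[C@@H]1[C@H]([C@H]2C(=O)CC[C@]2(C)[C@H](CC(C)C)c2c(OC)cc(OC)cc2OC)C1(C)C | intermediate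
29 | (2R,3R)-2-[(1R,3R)-2,2-dimethyl-3-(3-oxobutyl)cyclopropyl]-3-methyl-3-[(1S)-3-methyl-1-(2,4,6-trimethoxyphenyl)butyl]cyclopentan-1-one | CC(=O)CC[C@@H]1[C@H]([C@H]2C(=O)CC[C@]2(C)[C@H](CC(C)C)c2c(OC)cc(OC)cc2OC)C1(C)C | intermediate
30 | 3,5-bis[chloro(methoxy)methyl]aryl derivative of 29, epimers at the two CHCl carbons | CC(=O)CC[C@@H]1[C@H]([C@H]2C(=O)CC[C@]2(C)[C@H](CC(C)C)c2c(OC)c(C(Cl)OC)c(OC)c(C(Cl)OC)c2OC)C1(C)C | intermediate
31 | tri-O-methylmacrocarpal N | CC(=O)CC[C@@H]1[C@H]([C@H]2C(=O)CC[C@]2(C)[C@H](CC(C)C)c2c(OC)c(C=O)c(OC)c(C=O)c2OC)C1(C)C | intermediate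
32 | macrocarpal N | CC(=O)CC[C@@H]1[C@H]([C@H]2C(=O)CC[C@]2(C)[C@H](CC(C)C)c2c(O)c(C=O)c(O)c(C=O)c2O)C1(C)C | target

Total step count: 21. Longest linear sequence: 17 steps (steps 5 to 21, from 7).

Steps most likely to fail

1. Step 17. Several processes could compete with ring closure:
- Hydride capture at C1 before the ring closes.
- Chelation of the ketone oxygen to palladium, which turns C4 and the alkene away from the metal.
- Displacement of iodide by formate through addition–elimination.
- Attack on the wrong alkene face, if the rotamer with C6–H next to C4 reacts.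

The fallback sets out from 26 and lowers the oxidation level at C3. Luche reduction (NaBH4, CeCl3·7H2O, MeOH, −78 °C) should give the (Z)-iodoallylic alcohol F1. This compound is neither a Michael acceptor nor enolisable, so C4 is fixed and the epimer with the target C4 configuration can be separated. The other epimer can be returned to 26 with Dess–Martin periodinane. F1 is an unactivated (Z)-alkenyl iodide, the class for which formate-terminated 5-exo Heck cyclisation onto 1,1-disubstituted alkenes is established. Pd(OAc)2, PPh3 and HCO2Na in DMF should then give the cyclopentenol F2, with the fixed C4 centre holding the large C6 group trans to cPr*. Dess–Martin oxidation of F2 comes back to the route at 27.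

2. Step 13. Borylcupration may be slow at an alkene flanked by two branched carbons, and the cyclopropylcarbinyl carbonate may ionise in competition. The fallback sets out from 20 and replaces the boron relay by an umpolung of the π-allyl complex. Pd(PPh3)4 (cat.) with InI in THF should convert 20 through its π-allylpalladium into an allylindium reagent. This reagent adds through its more substituted terminus C4 to 22 and gives the silylalkynol F3. K2CO3 in MeOH removes the silyl group and comes back to the route at 24, bypassing 21 and 23.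

3. Step 21. Cleavage may stall after two of the three methyl ethers once the boron chelates have formed, or the dialdehyde may erode on long exposure to the Lewis acid. The fallback sets out from 29 and reverses the order of the last two operations. BBr3 (CH2Cl2, −78 → 0 °C) demethylates the aldehyde-free arene to the alkylphloroglucinol F4. Vilsmeier–Haack diformylation of this very electron-rich ring (POCl3, DMF, EtOAc, 0 °C → rt, then water), a known reaction of alkylphloroglucinols, comes back to the route at 32.

Further compounds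
F1 | step 17 | (1Z,6S)-4-cPr*-1-iodo-8-methyl-5-methylidene-6-(2,4,6-trimethoxyphenyl)non-1-en-3-ol, C4 as in the target, carbinol epimers | CC3(OCCO3)CC[C@@H]1[C@H]([C@@H](C(O)/C=C\I)C(=C)[C@H](CC(C)C)c2c(OC)cc(OC)cc2OC)C1(C)C
F2 | step 17 | 5-cPr*-4-methyl-4-[(1S)-3-methyl-1-(2,4,6-trimethoxyphenyl)butyl]cyclopent-2-en-1-ol, ring centres as in 27, carbinol epimers | CC3(OCCO3)CC[C@@H]1[C@H]([C@H]2C(O)C=C[C@]2(C)[C@H](CC(C)C)c2c(OC)cc(OC)cc2OC)C1(C)C
F3 | step 13 | (6S)-4-cPr*-8-methyl-5-methylidene-6-(2,4,6-trimethoxyphenyl)-1-(trimethylsilyl)non-1-yn-3-ol, mixture at C3 and C4 | CC3(OCCO3)CC[C@@H]1[C@H](C(C(O)C#C[Si](C)(C)C)C(=C)[C@H](CC(C)C)c2c(OC)cc(OC)cc2OC)C1(C)C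
F4 | step 21 | (2R,3R)-2-[(1R,3R)-2,2-dimethyl-3-(3-oxobutyl)cyclopropyl]-3-methyl-3-[(1S)-3-methyl-1-(2,4,6-trihydroxyphenyl)butyl]cyclopentan-1-one | CC(=O)CC[C@@H]1[C@H]([C@H]2C(=O)CC[C@]2(C)[C@H](CC(C)C)c2c(O)cc(O)cc2O)C1(C)C
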